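The route disconnects ring A at two neighbouring bonds at once. Ring A carries three contiguous functionalised carbons: C6 (hydroxyl), C1 (ester) and C2 (aryloxy, linked to C1′ of ring B). The C2–O ether bond and the C1–carboxyl bond are therefore made in one operation, when the ring B phenoxide and carbon dioxide add across a C1≡C2 aryne of ring A polarised by the C6 alkoxy group. No substitution at a hindered arene carbon is needed. The aryne precursor is a fully substituted 2-silylaryl triflate (C1 SiMe3, C2 OTf, C6 OMOM, C5 prenyl, C4 methyl) built from orcinol by two directed metalations. The partner is a benzylic-silylated salicyl alcohol from 2,4-dimethoxyphenol.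

Key step: step 10

Remark on numbering: ring A atoms carry the target numbering throughout (C1 carboxyl-bearing, C2 aryloxy, C3 H, C4 methyl, C5 prenyl, C6 hydroxyl). Ring B is numbered from the ether carbon C1′ (C2′ CH2O, C4′ and C6′ OMe). Prenyl means 3-methylbut-2-en-1-yl. The target has no stereocentre and no stereogenic double bond.

Assumption: orcinol, prenyl bromide and 2,4-dimethoxyphenol are bought.

Step 1
Reactants: 1 orcinol (5-methylbenzene-1,3-diol)
Product: 2 5-methyl-1,3-phenylene bis(N,N-diethylcarbamate)
Conditions: Et2NCOCl (2.4 equiv), K2CO3, MeCN, reflux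
Reagents that add atoms: N,N-diethylcarbamoyl chloride, CCN(CC)C(Cl)=O
Why: Base-mediated O-carbamoylation of both phenols installs two strong directing groups for ortho-metalation and keeps the ring symmetric, so no regiochemical question arises.

Step 2
Reactants: 2 5-methyl-1,3-phenylene bis(N,N-diethylcarbamate)
Product: 4 5-methyl-2-(trimethylsilyl)-1,3-phenylene bis(N,N-diethylcarbamate), via C1-aryllithium 3 (not isolated)
Conditions: s-BuLi, TMEDA, THF, −78 °C; then Me3SiCl, −78 °C → rt
Reagents that add atoms: chlorotrimethylsilane, C[Si](C)(C)Cl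
Why: Directed ortho-metalation should occur at C1, which lies between the two carbamate oxygens and is by far the most acidic ring position, and silylation at −78 °C (below the onset of anionic ortho-Fries rearrangement) puts SiMe3 on the carbon that later becomes one aryne terminus.

Step 3
Reactants: 4 5-methyl-2-(trimethylsilyl)-1,3-phenylene bis(N,N-diethylcarbamate); 5 prenyl bromide (1-bromo-3-methylbut-2-ene)
Product: 8 5-methyl-4-prenyl-2-(trimethylsilyl)-1,3-phenylene bis(N,N-diethylcarbamate), via C5-aryllithium 6 (not isolated), via C5-arylcopper 7 (not isolated)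
Conditions: s-BuLi, TMEDA, THF, −78 °C; CuBr·SMe2, −78 → −40 °C; then 5, −78 → 0 °C
Reagents that add atoms: none
Why: With C1 blocked, a second directed ortho-metalation can only take place at C5 (C3 is equivalent by symmetry), and transmetalation to monovalent copper before the allylic substitution should suppress both anionic ortho-Fries rearrangement and attack at the tertiary allyl terminus, giving the linear prenyl group.

Step 4
Reactants: 8 5-methyl-4-prenyl-2-(trimethylsilyl)-1,3-phenylene bis(N,N-diethylcarbamate)
Product: 9 5-methyl-4-prenyl-2-(trimethylsilyl)benzene-1,3-diol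
Conditions: LiAlH4, THF, 0 °C → reflux; aqueous potassium sodium tartrate work-up
Reagents that add atoms: none
Why: Hydride reduction of aryl carbamates releases both phenols under aprotic conditions that leave the aryl–silicon bond and the prenyl alkene untouched, and the neutral tartrate work-up avoids protodesilylation of the electron-rich arylsilane.

Step 5
Reactants: 9 5-methyl-4-prenyl-2-(trimethylsilyl)benzene-1,3-diol
Product: 10 3-hydroxy-5-methyl-4-prenyl-2-(trimethylsilyl)phenyl trifluoromethanesulfonate
Conditions: PhNTf2 (1.0 equiv), Et3N, CH2Cl2, 0 °C → rt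
Reagents that add atoms: N-phenylbis(trifluoromethanesulfonimide), O=S(=O)(N(c1ccccc1)S(=O)(=O)C(F)(F)F)C(F)(F)F
Why: Sterically controlled mono-O-sulfonylation should occur at the C2 hydroxyl, which has a free ortho position (C3–H), whereas the C6 hydroxyl is wedged between SiMe3 and the prenyl group, so one equivalent of the bulky, mild triflating agent under a tertiary amine base should leave C6–OH untouched.

Step 6
Reactants: 10 3-hydroxy-5-methyl-4-prenyl-2-(trimethylsilyl)phenyl trifluoromethanesulfonate
Product: 11 3-(methoxymethoxy)-5-methyl-4-prenyl-2-(trimethylsilyl)phenyl trifluoromethanesulfonate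
Conditions: MOMCl, i-Pr2NEt, CH2Cl2, 0 °C → rt
Reagents that add atoms: chloromethyl methyl ether, COCCl
Why: O-Alkylation of the remaining hindered phenol with a small, very reactive chloromethyl ether under a tertiary amine base avoids a free alkali-metal phenoxide, which could shift silicon from C1 to the C6 oxygen and release the aryne early, and it gives an acetal that is inert to fluoride and to carbanions.

Step 7
Reactants: 12 2,4-dimethoxyphenol
Product: 13 2-hydroxy-3,5-dimethoxybenzaldehyde
Conditions: MgCl2, Et3N, (CH2O)n, MeCN, reflux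
Reagents that add atoms: paraformaldehyde (as formaldehyde), C=O
Why: The magnesium-mediated ortho-formylation of phenols (Casnati–Skattebøl reaction) delivers the formyl group only ortho to the hydroxyl, and the single free ortho position of 12 is the one required.

Step 8
Reactants: 13 2-hydroxy-3,5-dimethoxybenzaldehyde
Product: 14 2-(hydroxymethyl)-4,6-dimethoxyphenol
Conditions: NaBH4, MeOH, 0 °C
Reagents that add atoms: none
Why: Borohydride reduction of the aldehyde should give the salicyl alcohol cleanly, with a near-neutral work-up to avoid ortho-quinone methide formation.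

Step 9
Reactants: 14 2-(hydroxymethyl)-4,6-dimethoxyphenol
Product: 15 2,4-dimethoxy-6-(triisopropylsilyloxymethyl)phenol
Conditions: TIPSCl (1.05 equiv), imidazole, CH2Cl2, 0 °C → rt
Reagents that add atoms: chlorotriisopropylsilane, CC(C)[Si](Cl)(C(C)C)C(C)C
Why: Chemoselective silylation should favour the primary benzylic hydroxyl over the phenol, which is flanked by two ortho substituents and hydrogen-bonded to the neighbouring methoxy group, so the phenol stays free for the coupling.

Step 10
Reactants: 11 3-(methoxymethoxy)-5-methyl-4-prenyl-2-(trimethylsilyl)phenyl trifluoromethanesulfonate; 15 2,4-dimethoxy-6-(triisopropylsilyloxymethyl)phenol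
Product: 20 2-[2,4-dimethoxy-6-(triisopropylsilyloxymethyl)phenoxy]-6-(methoxymethoxy)-4-methyl-5-prenylbenzoic acid, via potassium phenoxide 16 (not isolated), via ring A aryne 17 (not isolated), via C1-arylpotassium 18 (not isolated), via potassium carboxylate 19 (not isolated)
Conditions: 15 (1.5 equiv), KH, THF, 0 °C; then 11, KF, 18-crown-6, CO2 (1 atm), THF, 0 °C → rt; cold dilute HCl to pH 4
Reagents that add atoms: carbon dioxide, O=C=O
Why: Proposed new method: fluoride attacks the C1 silicon of 11 and the resulting carbanion expels the C2 triflate to give aryne 17; the crowded potassium phenoxide 16 then adds at C2 to form the diaryl ether C–O bond, and the C1 carbanion 18, held between the C6 and C2 oxygens, is captured by carbon dioxide to form the C1–carboxyl C–C bond (19). The closest known reaction types are the fluoride-induced O-arylation of phenols by arynes from 2-silylaryl triflates and the three-component coupling of arynes with amines and carbon dioxide to anthranilic acids; new here is an anionic oxygen nucleophile in the carboxylative coupling, where phenoxide and carbon dioxide equilibrate with an aryl carbonate, which the two ortho substituents of 16 should disfavour and which stays reversible in any case. No ring closes and no stereocentre forms. Regioselectivity (oxygen at C2, carboxyl at C1) is required and is secured by the inductively withdrawing C6 alkoxy group, which polarises the aryne so that the nucleophile enters at the remote terminus C2, and by the unsubstituted C3 next to C2; C-arylation of the phenoxide is excluded because its ortho and para positions are all substituted. Carboxylation must outrun protonation, which is secured by the aprotic medium, the preformed potassium salt (hydrogen gas is the only by-product of its formation) and the silyl ether on the ring B benzylic oxygen, which leaves 18 without an internal electrophile or acidic hydrogen.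

Step 11
Reactants: 20 2-[2,4-dimethoxy-6-(triisopropylsilyloxymethyl)phenoxy]-6-(methoxymethoxy)-4-methyl-5-prenylbenzoic acid
Product: 21 methyl 2-[2,4-dimethoxy-6-(triisopropylsilyloxymethyl)phenoxy]-6-(methoxymethoxy)-4-methyl-5-prenylbenzoate
Conditions: MeI, K2CO3, DMF, rt
Reagents that add atoms: iodomethane, CI
Why: SN2 O-alkylation of the carboxylate is insensitive to the two ortho substituents that would block Fischer esterification, and the acetal, silyl ether and alkene are inert to these conditions.

Step 12
Reactants: 21 methyl 2-[2,4-dimethoxy-6-(triisopropylsilyloxymethyl)phenoxy]-6-(methoxymethoxy)-4-methyl-5-prenylbenzoate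
Product: 22 methyl 2-[2,4-dimethoxy-6-(triisopropylsilyloxymethyl)phenoxy]-6-hydroxy-4-methyl-5-prenylbenzoate
Conditions: PPTS, MeOH, 55 °C
Reagents that add atoms: none
Why: Acid-catalysed transacetalisation to methanol should remove the aryl methoxymethyl ether, helped by the hydrogen bond that the freed C6 phenol forms with the ester carbonyl, while the weak pyridinium acid leaves the triisopropylsilyl ether intact and is too weak to cyclise the ortho-prenyl phenol to a chroman.

Step 13
Reactants: 22 methyl 2-[2,4-dimethoxy-6-(triisopropylsilyloxymethyl)phenoxy]-6-hydroxy-4-methyl-5-prenylbenzoate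
Product: 23 methyl 2-[2-(hydroxymethyl)-4,6-dimethoxyphenoxy]-6-hydroxy-4-methyl-5-prenylbenzoate (CNP0583011.0)
Conditions: Bu4NF, AcOH, THF, 0 °C → rt
Reagents that add atoms: none
Why: Fluoride-mediated cleavage of the primary silyl ether, buffered with acetic acid so that neither the phenoxide nor the benzylic alkoxide attacks the neighbouring methyl ester, should release the target.

Compound list
1 | orcinol (5-methylbenzene-1,3-diol) | Cc1cc(O)cc(O)c1 | starting material
2 | 5-methyl-1,3-phenylene bis(N,N-diethylcarbamate) | CCN(CC)C(=O)Oc1cc(C)cc(OC(=O)N(CC)CC)c1 | intermediate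
3 | C1-aryllithium of 2 (2-lithio-5-methyl-1,3-phenylene bis(N,N-diethylcarbamate)) | [Li]c1c(OC(=O)N(CC)CC)cc(C)cc1OC(=O)N(CC)CC | intermediate (not isolated)
4 | 5-methyl-2-(trimethylsilyl)-1,3-phenylene bis(N,N-diethylcarbamate) | C[Si](C)(C)c1c(OC(=O)N(CC)CC)cc(C)cc1OC(=O)N(CC)CC | intermediate
5 | prenyl bromide (1-bromo-3-methylbut-2-ene) | CC(C)=CCBr | starting material
6 | C5-aryllithium of 4 (4-lithio-5-methyl-2-(trimethylsilyl)-1,3-phenylene bis(N,N-diethylcarbamate)) | [Li]c1c(C)cc(OC(=O)N(CC)CC)c([Si](C)(C)C)c1OC(=O)N(CC)CC | intermediate (not isolated)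
7 | C5-arylcopper of 4 | [Cu]c1c(C)cc(OC(=O)N(CC)CC)c([Si](C)(C)C)c1OC(=O)N(CC)CC | intermediate (not isolated)
8 | 5-methyl-4-prenyl-2-(trimethylsilyl)-1,3-phenylene bis(N,N-diethylcarbamate) | CC(C)=CCc1c(C)cc(OC(=O)N(CC)CC)c([Si](C)(C)C)c1OC(=O)N(CC)CC | intermediate
9 | 5-methyl-4-prenyl-2-(trimethylsilyl)benzene-1,3-diol | CC(C)=CCc1c(C)cc(O)c([Si](C)(C)C)c1O | intermediate
10 | 3-hydroxy-5-methyl-4-prenyl-2-(trimethylsilyl)phenyl trifluoromethanesulfonate | CC(C)=CCc1c(C)cc(OS(=O)(=O)C(F)(F)F)c([Si](C)(C)C)c1O | intermediate
11 | 3-(methoxymethoxy)-5-methyl-4-prenyl-2-(trimethylsilyl)phenyl trifluoromethanesulfonate (aryne precursor) | CC(C)=CCc1c(C)cc(OS(=O)(=O)C(F)(F)F)c([Si](C)(C)C)c1OCOC | intermediate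
12 | 2,4-dimethoxyphenol | COc1ccc(O)c(OC)c1 | starting material
13 | 2-hydroxy-3,5-dimethoxybenzaldehyde | COc1cc(OC)c(O)c(C=O)c1 | intermediate
14 | 2-(hydroxymethyl)-4,6-dimethoxyphenol | COc1cc(CO)c(O)c(OC)c1 | intermediate
15 | 2,4-dimethoxy-6-(triisopropylsilyloxymethyl)phenol | CC(C)[Si](OCc1cc(OC)cc(OC)c1O)(C(C)C)C(C)C | intermediate
16 | potassium 2,4-dimethoxy-6-(triisopropylsilyloxymethyl)phenoxide | CC(C)[Si](OCc1cc(OC)cc(OC)c1[O-])(C(C)C)C(C)C.[K+] | intermediate (not isolated)
17 | ring A aryne (3-(methoxymethoxy)-5-methyl-4-prenylbenzyne, triple bond C1≡C2) | COCOC1=C(CC=C(C)C)C(C)=CC#C1 | intermediate (not isolated)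
18 | C1-arylpotassium (2-aryloxy-6-(methoxymethoxy)-4-methyl-5-prenylphenylpotassium) | [K]c1c(OCOC)c(CC=C(C)C)c(C)cc1Oc1c(CO[Si](C(C)C)(C(C)C)C(C)C)cc(OC)cc1OC | intermediate (not isolated)
19 | potassium 2-[2,4-dimethoxy-6-(triisopropylsilyloxymethyl)phenoxy]-6-(methoxymethoxy)-4-methyl-5-prenylbenzoate | CC(C)=CCc1c(C)cc(Oc2c(CO[Si](C(C)C)(C(C)C)C(C)C)cc(OC)cc2OC)c(C(=O)[O-])c1OCOC.[K+] | intermediate (not isolated)
20 | 2-[2,4-dimethoxy-6-(triisopropylsilyloxymethyl)phenoxy]-6-(methoxymethoxy)-4-methyl-5-prenylbenzoic acid | CC(C)=CCc1c(C)cc(Oc2c(CO[Si](C(C)C)(C(C)C)C(C)C)cc(OC)cc2OC)c(C(=O)O)c1OCOC | intermediate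
21 | methyl 2-[2,4-dimethoxy-6-(triisopropylsilyloxymethyl)phenoxy]-6-(methoxymethoxy)-4-methyl-5-prenylbenzoate | CC(C)=CCc1c(C)cc(Oc2c(CO[Si](C(C)C)(C(C)C)C(C)C)cc(OC)cc2OC)c(C(=O)OC)c1OCOC | intermediate
22 | methyl 2-[2,4-dimethoxy-6-(triisopropylsilyloxymethyl)phenoxy]-6-hydroxy-4-methyl-5-prenylbenzoate | CC(C)=CCc1c(C)cc(Oc2c(CO[Si](C(C)C)(C(C)C)C(C)C)cc(OC)cc2OC)c(C(=O)OC)c1O | intermediate
23 | methyl 2-[2-(hydroxymethyl)-4,6-dimethoxyphenoxy]-6-hydroxy-4-methyl-5-prenylbenzoate | COC(=O)c1c(Oc2c(CO)cc(OC)cc2OC)cc(C)c(CC=C(C)C)c1O | target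

Total step count: 13. Longest linear sequence: 10 steps (steps 1–6, then 10–13); the ring B branch is 3 steps (7–9).

Steps most likely to fail

Step 10. The phenoxide may be held back as its aryl carbonate under carbon dioxide, so that addition to the aryne becomes slow or the carbonate oxygen adds instead. The C1 carbanion may also be protonated by adventitious acid before it is carboxylated. The fallback splits the two bond formations into known reactions and sets out from 11 and 15. CsF in MeCN at room temperature (fluoride-induced O-arylation of a phenol by an aryne, with the carbanion protonated by the phenol and the solvent) should give the diaryl ether without the carboxyl group, triisopropyl({3,5-dimethoxy-2-[3-(methoxymethoxy)-5-methyl-4-prenylphenoxy]benzyl}oxy)silane F1. Directed ortho-metalation of F1 with n-BuLi and TMEDA in THF at −78 → −30 °C should take place at ring A C1, the only position flanked by the chelating methoxymethoxy group and a second oxygen. The low temperature is kept to spare the ring B position between the two methoxy groups. This gives the C1-aryllithium of the diaryl ether F2, which carbon dioxide should convert into lithium 2-aryloxy-6-(methoxymethoxy)-4-methyl-5-prenylbenzoate F3. Acidification to pH 4 returns to the route at 20.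

Step 6. Deprotonation of the C6 hydroxyl next to the C1 silicon may trigger a shift of silicon from carbon to oxygen and loss of the C2 triflate, releasing the aryne prematurely; alkylation of the doubly flanked phenol may also stall. The fallback sets out from diol 9 and puts the acetal on before the triflate exists. TBSCl and imidazole in DMF at 0 °C should silylate the less hindered C2 hydroxyl to give 3-(tert-butyldimethylsilyloxy)-5-methyl-6-prenyl-2-(trimethylsilyl)phenol F4. MOMCl with i-Pr2NEt (or NaH, now harmless because no leaving group is present) should give tert-butyl[3-(methoxymethoxy)-5-methyl-4-prenyl-2-(trimethylsilyl)phenoxy]dimethylsilane F5. KHF2 in MeOH at room temperature, which is selective for phenolic silyl ethers, should give 3-(methoxymethoxy)-5-methyl-4-prenyl-2-(trimethylsilyl)phenol F6. Triflation with PhNTf2 and Et3N in CH2Cl2 comes back to the route at 11.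

Step 3. The arylcopper may attack the tertiary allyl terminus of prenyl bromide, giving the 1,1-dimethylallyl isomer. Coupling at the carbon flanked by methyl and carbamate may also be so slow that the metalated carbamate rearranges on warming. The fallback sets out from 4 through the same aryllithium 6, which is trapped at −78 °C with allyl bromide; both modes of allylic attack lead to the same product, 4-allyl-5-methyl-2-(trimethylsilyl)-1,3-phenylene bis(N,N-diethylcarbamate) F7. Cross-metathesis of F7 with an excess of 2-methyl-2-butene and second-generation Grubbs catalyst in CH2Cl2 at 40 °C should turn the allyl into the prenyl group and come back to the route at 8.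

Further compounds
F1 | step 10 | triisopropyl({3,5-dimethoxy-2-[3-(methoxymethoxy)-5-methyl-4-prenylphenoxy]benzyl}oxy)silane | CC(C)=CCc1c(C)cc(Oc2c(CO[Si](C(C)C)(C(C)C)C(C)C)cc(OC)cc2OC)cc1OCOC
F2 | step 10 | C1-aryllithium of the diaryl ether F1 | [Li]c1c(OCOC)c(CC=C(C)C)c(C)cc1Oc1c(CO[Si](C(C)C)(C(C)C)C(C)C)cc(OC)cc1OC
F3 | step 10 | lithium 2-[2,4-dimethoxy-6-(triisopropylsilyloxymethyl)phenoxy]-6-(methoxymethoxy)-4-methyl-5-prenylbenzoate | CC(C)=CCc1c(C)cc(Oc2c(CO[Si](C(C)C)(C(C)C)C(C)C)cc(OC)cc2OC)c(C(=O)[O-])c1OCOC.[Li+]
F4 | step 6 | 3-(tert-butyldimethylsilyloxy)-5-methyl-6-prenyl-2-(trimethylsilyl)phenol | CC(C)=CCc1c(C)cc(O[Si](C)(C)C(C)(C)C)c([Si](C)(C)C)c1O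
F5 | step 6 | tert-butyl[3-(methoxymethoxy)-5-methyl-4-prenyl-2-(trimethylsilyl)phenoxy]dimethylsilane | CC(C)=CCc1c(C)cc(O[Si](C)(C)C(C)(C)C)c([Si](C)(C)C)c1OCOC
F6 | step 6 | 3-(methoxymethoxy)-5-methyl-4-prenyl-2-(trimethylsilyl)phenol | CC(C)=CCc1c(C)cc(O)c([Si](C)(C)C)c1OCOC
F7 | step 3 | 4-allyl-5-methyl-2-(trimethylsilyl)-1,3-phenylene bis(N,N-diethylcarbamate) | C=CCc1c(C)cc(OC(=O)N(CC)CC)c([Si](C)(C)C)c1OC(=O)N(CC)CC
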